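**Retrosynthetic overview**
1. The two pyranone rings (C and D) are disconnected first. C2 and C2' go back to diethyl carbonate and the 4- and 4'-O-methyl groups to dimethyl sulfate, which leaves a biaryl built from two ortho-hydroxyacetophenones.
2. The strategy rests on the pattern of benzene ring A (C4a, C5, C6, C7, C8, C8a) and ring B (the primed atoms). The oxygens at C7/C8a (C7'/C8a') are meta to each other, and the methyl-bearing C5 (C5') is next to the acyl-bearing C4a (C4a'). This is what a 1,3-dioxygenated diene C6–C7–C8–C8a (C6'–C7'–C8'–C8a') leaves when it adds to the triple bond of pent-3-yn-2-one (C5–C4a, C5'–C4a').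
3. Both benzene rings are opened together at C5–C6, C4a–C8a, C5'–C6' and C4a'–C8a'. This gives an acyclic bis(silyl ketene acetal) in which C6 of one diene is already bonded to C8' of the other.
4. The crowded C6–C8' axis therefore goes back to an unhindered SN2 alkylation of methyl acetoacetate (its C2 = C8') by methyl (E)-4-bromo-3-methoxybut-2-enoate (its C4 = C6). Acid-free O-methylation and twofold γ-enolisation/silylation then complete the precursor.
5. Order of ring formation: rings A and B in one operation, then rings C and D in one operation.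

Key step: step 4

Assumption: the target SMILES carries no axial descriptor, so the racemic pair of C6–C8' atropisomers is the goal. Coumarin numbering (unprimed unit linked at C6, primed unit at C8') is used for all intermediates.

**Step 1**
Reactants: 1 methyl acetoacetate; 2 methyl (E)-4-bromo-3-methoxybut-2-enoate
Product: 3 dimethyl (2E)-5-acetyl-3-methoxyhex-2-enedioate (racemic at C5; chain C4 = coumarin C6, chain C5 = C8')
Conditions: 1 (1.3 equiv), NaH (1.2 equiv), THF, 0 °C; then 2 (1.0 equiv), 0 °C to rt
Reagents that add atoms: none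
Why: SN2 alkylation of the stabilised acetoacetate enolate at the primary allylic bromide is fast at or below room temperature, the excess of 1 holds back dialkylation, the weakly basic enolate leaves the β-methoxy enoate untouched, and the new C5 stereocentre is racemic and is erased in step 2.

**Step 2**
Reactants: 3 dimethyl (2E)-5-acetyl-3-methoxyhex-2-enedioate
Product: 4 dimethyl (2E,5E)-3-methoxy-5-(1-methoxyethylidene)hex-2-enedioate
Conditions: KN(SiMe3)2 (1.05 equiv), 18-crown-6 (1.1 equiv), THF, −78 °C; MeOTf (1.2 equiv), −78 to −20 °C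
Reagents that add atoms: methyl trifluoromethanesulfonate, COS(=O)(=O)C(F)(F)F
Why: O-alkylation of a dissociated potassium β-keto ester enolate by a hard methylating agent, helped by the α-substituent that hinders C-methylation, replaces the usual orthoformate/acid enol etherification because 3 is a masked 1,4-diketone (acetyl C=O and the C3 enol ether) that acid would drain into a furan by Paal–Knorr closure; the free W-shaped enolate should give mainly the E isomer (OMe trans to CO2Me), and any Z isomer gives the same dienolate in step 3.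

**Step 3**
Reactants: 4 dimethyl (2E,5E)-3-methoxy-5-(1-methoxyethylidene)hex-2-enedioate
Product: 5 linked bis-diene CH2=C(OMe)–C[=C(OMe)OSiMe3]–CH=C(OMe)–CH=C(OMe)OSiMe3, (1Z,3Z)-1,3,6-trimethoxy-5-[(Z)-methoxy(trimethylsilyloxy)methylidene]-1-(trimethylsilyloxy)hepta-1,3,6-triene
Conditions: Me3SiCl (3 equiv), then commercial LiN(iPr)2 solution (2.5 equiv) added slowly, THF, −78 to 0 °C; evaporation, dry pentane, filtration under argon; used crude
Reagents that add atoms: chlorotrimethylsilane, C[Si](C)(C)Cl
Why: Carbonyl-directed γ-deprotonation and O-silylation of β-methoxy enoates is the standard entry to 1,3-dimethoxy-1-silyloxybutadienes; with Me3SiCl present from the start each dienolate is trapped before the next proton is removed, so no dianion is needed, and allylic 1,3-strain against the ester-derived terminus places C8' trans to C8 on the new C6=C7 bond.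

**Step 4**
Reactants: 5 linked bis-diene; 6 pent-3-yn-2-one
Product: 9 1-[3-(3-acetyl-4-hydroxy-6-methoxy-2-methylphenyl)-2-hydroxy-4-methoxy-6-methylphenyl]ethanone (racemic axis), via twofold cycloadduct 7 (not isolated), via bis(trimethylsilyl) ether 8 (not isolated)
Conditions: 6 (5 equiv), MeC(OSiMe3)=NSiMe3 (BSA, 2.5 equiv), toluene, 110 °C, sealed tube; then 1 M HCl, THF, rt
Reagents that add atoms: none
Why: Proposed new method: each half of 5 is a 1,3-dimethoxy-1-silyloxybutadiene whose two donor oxygens put the largest coefficient on the unoxygenated terminus (C6, C6'), so this carbon bonds ahead to the β-carbon of 6 while the ketene acetal carbon (C8a, C8a') closes onto the α-carbon in a concerted but strongly asynchronous [4+2] addition, which places methyl at C5/C5' and acetyl at C4a/C4a'. The closest known reaction type is the Diels–Alder/aromatisation of single 1,3-dialkoxy-1-silyloxybutadienes with acetylenic ketones and esters to resorcinol monoethers, whereas a twofold version on two such dienes joined terminus-to-C2 has not been shown. Ring A closes by forming C5–C6 and C4a–C8a and ring B by forming C5'–C6' and C4a'–C8a', each as a six-membered intermolecular [4+2] closure followed by 1,4-loss of methanol (H from C6 or C6', OMe from C8a or C8a') to the aryl silyl ether, which dilute acid cleaves to the acetyl-chelated phenol. The sp3 centres of 7 are transient, no stereocentre remains, and the tetra-ortho-substituted C6–C8' axis appears only on aromatisation and forms as the racemate. Periselectivity among three diene units is needed, and it is secured because the third unit (C7=C6–C8'=C8a') has two fully substituted termini whose donors oppose each other, while the C6=C7 geometry (C8' trans to C8) puts C8' on the outside of the s-cis diene and bars 6π-electrocyclisation of the C8a'=C8'–C6=C7–C8=C8a triene. The methanol released by the first aromatisation would protonate the surviving ketene acetal, so BSA is present as a neutral scavenger and 6 is used in excess.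

**Step 5**
Reactants: 9 1-[3-(3-acetyl-4-hydroxy-6-methoxy-2-methylphenyl)-2-hydroxy-4-methoxy-6-methylphenyl]ethanone
Product: 10 4,4'-dihydroxy-7,7'-dimethoxy-5,5'-dimethyl-6,8'-bi(2H-chromen-2-one) (racemic axis)
Conditions: NaH (8 equiv), (EtO)2CO (10 equiv), toluene, 110 °C; then 1 M HCl
Reagents that add atoms: diethyl carbonate, CCOC(=O)OCC
Why: Claisen-type acylation of each acetyl enolate by diethyl carbonate with lactonisation onto the neighbouring phenoxide is the classical 4-hydroxycoumarin synthesis from ortho-hydroxyacetophenones, it tolerates the flanking C5 methyl group, and formation of the stabilised 4-oxidocoumarin salts drives both closures (rings C and D).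

**Step 6**
Reactants: 10 4,4'-dihydroxy-7,7'-dimethoxy-5,5'-dimethyl-6,8'-bi(2H-chromen-2-one)
Product: 11 4,4',7,7'-tetramethoxy-5,5'-dimethyl-6,8'-bi(2H-chromen-2-one) (target, racemic axis)
Conditions: Me2SO4 (3 equiv), K2CO3 (4 equiv), acetone, reflux
Reagents that add atoms: dimethyl sulfate, COS(=O)(=O)OC
Why: O-alkylation of the vinylogous acid of a 4-hydroxycoumarin with Me2SO4/K2CO3 in acetone should favour the 4-methoxycoumarin over the 2-methoxychromone or the C3-methyl product, and no other site in 10 is nucleophilic.

**Compound list**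
1 | methyl acetoacetate | CC(=O)CC(=O)OC | starting material
2 | methyl (E)-4-bromo-3-methoxybut-2-enoate | CO/C(CBr)=C/C(=O)OC | starting material
3 | dimethyl (2E)-5-acetyl-3-methoxyhex-2-enedioate (racemic) | CO/C(CC(C(C)=O)C(=O)OC)=C/C(=O)OC | intermediate
4 | dimethyl (2E,5E)-3-methoxy-5-(1-methoxyethylidene)hex-2-enedioate | CO/C(C/C(C(=O)OC)=C(/C)OC)=C/C(=O)OC | intermediate
5 | (1Z,3Z)-1,3,6-trimethoxy-5-[(Z)-methoxy(trimethylsilyloxy)methylidene]-1-(trimethylsilyloxy)hepta-1,3,6-triene (linked bis-diene) | C=C(OC)/C(=C(/OC)O[Si](C)(C)C)/C=C(OC)/C=C(/OC)O[Si](C)(C)C | intermediate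
6 | pent-3-yn-2-one | CC#CC(C)=O | starting material
7 | twofold [4+2] adduct, two linked cyclohexa-1,4-dienes each with a C(OMe)(OSiMe3) carbon (diastereomer mixture, drawn before loss of methanol) | CC(=O)C1=C(C)C(C(OC)=CC1(OC)O[Si](C)(C)C)C1=C(OC)CC(C)=C(C(C)=O)C1(OC)O[Si](C)(C)C | intermediate
8 | bis(trimethylsilyl) ether of 9 | CC(=O)c1c(O[Si](C)(C)C)cc(OC)c(c1C)-c1c(OC)cc(C)c(C(C)=O)c1O[Si](C)(C)C | intermediate
9 | 1-[3-(3-acetyl-4-hydroxy-6-methoxy-2-methylphenyl)-2-hydroxy-4-methoxy-6-methylphenyl]ethanone | CC(=O)c1c(O)cc(OC)c(c1C)-c1c(OC)cc(C)c(C(C)=O)c1O | intermediate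
10 | 4,4'-dihydroxy-7,7'-dimethoxy-5,5'-dimethyl-6,8'-bi(2H-chromen-2-one) | COc1cc2oc(=O)cc(O)c2c(C)c1-c1c(OC)cc(C)c2c(O)cc(=O)oc12 | intermediate
11 | 4,4',7,7'-tetramethoxy-5,5'-dimethyl-6,8'-bi(2H-chromen-2-one) | COc1cc2oc(=O)cc(OC)c2c(C)c1-c1c(OC)cc(C)c2c(OC)cc(=O)oc12 | target

Total step count: 6. Longest linear sequence: 6 steps (1 or 2 to 11).

**Steps most likely to fail**

**Step 4.**
- Risk: the second ketene acetal may be protonated before it reacts. The addition may stall at the open-chain Michael stage. The crowded C6 terminus may refuse the internal alkyne while the tetraene decays thermally.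
- Fallback (known chemistry, from 6 back to 9): the cycloaddition is kept only in its known single, unhindered form, and the axis is made by cross-coupling.
- Compound 6 is heated with (1Z)-1,3-dimethoxy-1-(trimethylsilyloxy)buta-1,3-diene F1 (LiN(iPr)2/Me3SiCl on commercial methyl (E)-3-methoxybut-2-enoate). Acid work-up gives 1-(2-hydroxy-4-methoxy-6-methylphenyl)ethanone F2.
- Me2SO4/K2CO3 gives 1-(2,4-dimethoxy-6-methylphenyl)ethanone F3.
- NBS in MeCN should brominate the position between methyl and methoxy (para to the other methoxy group), giving 1-(3-bromo-4,6-dimethoxy-2-methylphenyl)ethanone F4.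
- Suzuki–Miyaura coupling with commercial (2,6-dimethoxy-4-methylphenyl)boronic acid (Pd(OAc)2, SPhos, K3PO4, toluene/water, 100 °C) gives 1-[3-(2,6-dimethoxy-4-methylphenyl)-4,6-dimethoxy-2-methylphenyl]ethanone F5.
- Friedel–Crafts acetylation (AcCl, TiCl4, CH2Cl2) should go to the acyl-free ring, whose two open positions are equivalent, giving 1-[3-(3-acetyl-4,6-dimethoxy-2-methylphenyl)-2,4-dimethoxy-6-methylphenyl]ethanone F6.
- BCl3 (CH2Cl2, −78 to 0 °C) cleaves only the two methoxy groups chelated to an acetyl group and delivers 9.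

**Step 3.**
- Risk: the second enolisation may stay incomplete, carbon may be silylated in place of oxygen, or one ketene acetal may hydrolyse during isolation.
- Fallback (from 4 back to 9): the rings are built one at a time, so a bis(ketene acetal) is never needed.
- One equivalent of LiN(iPr)2/Me3SiCl should remove the doubly allylic proton at C6 first, giving methyl 4,6-dimethoxy-2-(1-methoxyethylidene)-6-(trimethylsilyloxy)hexa-3,5-dienoate F7.
- Cycloaddition with 6 and acid work-up close ring A as methyl (E)-2-(3-acetyl-4-hydroxy-6-methoxy-2-methylphenyl)-3-methoxybut-2-enoate F8.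
- Excess LiN(iPr)2/Me3SiCl silylates the phenol, the acetyl enolate and the γ-methyl dienolate in one operation. This gives 1,3-dimethoxy-2-[6-methoxy-2-methyl-4-(trimethylsilyloxy)-3-(1-trimethylsilyloxyethenyl)phenyl]-1-(trimethylsilyloxy)buta-1,3-diene F9.
- A second cycloaddition with 6 and acid work-up, which also frees the phenol and the acetyl group, close ring B and give 9.

**Step 2.**
- Risk: methylation may occur at carbon to give a quaternary centre, or the enolate oxygen may close onto C3 with loss of methoxide on the way to a furan.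
- Fallback (from 3 back to 9): the enol oxygen is silylated instead of methylated, and the methyl group is added after ring formation.
- Me3SiCl/Et3N (toluene, rt) gives dimethyl (2E)-3-methoxy-5-[1-(trimethylsilyloxy)ethylidene]hex-2-enedioate F10.
- The conditions of step 3 give (1Z,3Z)-1,3-dimethoxy-5-[(Z)-methoxy(trimethylsilyloxy)methylidene]-1,6-bis(trimethylsilyloxy)hepta-1,3,6-triene F11.
- The conditions of step 4 with 6 give 1-[3-(3-acetyl-4-hydroxy-6-methoxy-2-methylphenyl)-2,4-dihydroxy-6-methylphenyl]ethanone F12.
- Only the C7' hydroxyl of F12 lacks a hydrogen bond to an acetyl group, so one equivalent of MeI with K2CO3 in acetone should give 9.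

**Further compounds**
F1 | step 4 | (1Z)-1,3-dimethoxy-1-(trimethylsilyloxy)buta-1,3-diene | C=C(OC)/C=C(/OC)O[Si](C)(C)C
F2 | step 4 | 1-(2-hydroxy-4-methoxy-6-methylphenyl)ethanone | CC(=O)c1c(C)cc(OC)cc1O
F3 | step 4 | 1-(2,4-dimethoxy-6-methylphenyl)ethanone | CC(=O)c1c(C)cc(OC)cc1OC
F4 | step 4 | 1-(3-bromo-4,6-dimethoxy-2-methylphenyl)ethanone | CC(=O)c1c(C)c(Br)c(OC)cc1OC
F5 | step 4 | 1-[3-(2,6-dimethoxy-4-methylphenyl)-4,6-dimethoxy-2-methylphenyl]ethanone | CC(=O)c1c(C)c(c(OC)cc1OC)-c1c(OC)cc(C)cc1OC
F6 | step 4 | 1-[3-(3-acetyl-4,6-dimethoxy-2-methylphenyl)-2,4-dimethoxy-6-methylphenyl]ethanone | CC(=O)c1c(C)c(c(OC)cc1OC)-c1c(OC)cc(C)c(C(C)=O)c1OC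
F7 | step 3 | methyl 4,6-dimethoxy-2-(1-methoxyethylidene)-6-(trimethylsilyloxy)hexa-3,5-dienoate | C/C(OC)=C(C(=O)OC)/C=C(OC)/C=C(/OC)O[Si](C)(C)C
F8 | step 3 | methyl (E)-2-(3-acetyl-4-hydroxy-6-methoxy-2-methylphenyl)-3-methoxybut-2-enoate | C/C(OC)=C(C(=O)OC)/c1c(C)c(C(C)=O)c(O)cc1OC
F9 | step 3 | 1,3-dimethoxy-2-[6-methoxy-2-methyl-4-(trimethylsilyloxy)-3-(1-trimethylsilyloxyethenyl)phenyl]-1-(trimethylsilyloxy)buta-1,3-diene | C=C(OC)/C(=C(/OC)O[Si](C)(C)C)c1c(C)c(C(=C)O[Si](C)(C)C)c(O[Si](C)(C)C)cc1OC
F10 | step 2 | dimethyl (2E)-3-methoxy-5-[1-(trimethylsilyloxy)ethylidene]hex-2-enedioate (E/Z mixture at the silyl enol ether) | CO/C(CC(C(=O)OC)=C(C)O[Si](C)(C)C)=C/C(=O)OC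
F11 | step 2 | (1Z,3Z)-1,3-dimethoxy-5-[(Z)-methoxy(trimethylsilyloxy)methylidene]-1,6-bis(trimethylsilyloxy)hepta-1,3,6-triene | C=C(O[Si](C)(C)C)/C(=C(/OC)O[Si](C)(C)C)/C=C(OC)/C=C(/OC)O[Si](C)(C)C
F12 | step 2 | 1-[3-(3-acetyl-4-hydroxy-6-methoxy-2-methylphenyl)-2,4-dihydroxy-6-methylphenyl]ethanone | CC(=O)c1c(O)cc(OC)c(c1C)-c1c(O)cc(C)c(C(C)=O)c1O
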